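All runs are calculated with made-up constants; scatter was added.

It would have been easy to see substrate still standing in the flask and conclude that it needed more time. I looked at how the rate fell before trusting that reading. The flask is the one followed in the gamma run, and the delta run was made earlier with more substrate.

| setting | gamma | delta | flask |
|---|---|---|---|
| substrate | 0.80 M | 1.6 M | 0.80 M |
| partner | 0.80 M | 0.80 M | 0.800 M |
| protic impurity | 0.40 M | 0.40 M | 0.400 M |
| remark | the very flask that is asked about, followed so far | run made earlier |  |
| time |  |  | 40 h |

- gamma (time / h: target / %, substrate / %): 6.00: 35, 64; 12.0: 34, 65; 15.0: 36, 66; 25.0: 32, 63; 30.0: 37, 67; 40.0: 36, 65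
- delta (time / h: target / %, substrate / %): 0.250: 15, 89; 0.333: 18, 84; 0.500: 19, 79; 0.833: 22, 77; 1.33: 23, 76; 2.00: 26, 75; 3.00: 23, 69

(standard deviation of a reading: 2 percentage points)

- target taken out counts as made
- steps thought possible: substrate + partner -> target; 2 partner -> side product; partner + protic impurity -> quenched reagent
- additions bring no volume worth counting

- north-east: at 40 h take out 90% of the target then present, then wait 3.0 d
- south-east: at 40 h add partner, 50.0% of the amount charged, then wait 3.0 d
- north-west: change nothing and wait 3.0 d more
- south: at 40 h add substrate, 50.0% of the amount charged, then wait 3.0 d

* target, in percent of the substrate first charged, at 40 h
* the remedy with the largest gain of target, or "none" below 2 percentage points (north-east / south-east / north-west / south / none)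
* target present, with what was taken out counted in, in percent of the substrate first charged, after south-east
* target present, with what was taken out counted in, in percent of the substrate first charged, after south

I took the rate of target formation as proportional to substrate times partner, as the step is written. From the delta run, I read r, the mean rate up to the first reading, and s, a later mean rate:

r = 0.960 M h⁻¹, s = 0.0747 M h⁻¹, so r/s = 12.9

In the delta run, substrate read 76% at 1.33 h, which gives a slowing factor of about 1.32. That left a factor of 9.77 for partner, so partner slowed the rate more than substrate did.

In the gamma run, the target readings from 6.00 h to 40.0 h showed no trend that stood out from their standard deviation of 2 percentage points. Yet substrate, at 65%, accounted for a slowing factor of just 1.54. The accumulated slowing therefore pointed to partner, so I counted what partner had delivered. I defined the partner yield φ as the target made per partner charged: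

φ = mean target × substrate charged / partner charged = 35.0%

Taking out target, waiting and adding substrate bring no new partner, so I reckoned no gain from them and 35.0% after south. Adding partner, with φ assumed unchanged, gave me:

target after south-east = φ × (partner charged + partner added) / substrate charged = 52.5%

The forecast gave 35% now, chose south-east, and put south-east at 63%, above my figure, and south at 35%, holding that “Removing target, waiting, or adding substrate does nothing without partner”.

The flask gave 35.3% at 40 h; the remedy with the largest gain was south-east, and target reached 57.2% after south-east and 35.3% after south.

    substrate + partner → target (k = 0.0230 M⁻¹ min⁻¹)
    2 partner → side product (k = 0.0230 M⁻¹ min⁻¹)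
    partner + protic impurity → quenched reagent (k = 0.0500 M⁻¹ min⁻¹)

Target in the flask stood at 35.3% because partner, the limiting reagent, was down to 0% of its charge; the same run without that depletion reaches 100%. The added partner in this flask returned 43.8% of itself as target, more than φ. For the neighbour charged with 0.32 M of partner, φ gives 14.0%, and that flask gave 16.8%.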